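**Retrosynthetic overview** (ring numbered C1(=O), C2(OH), C3(chain), C4(=O), C5(OMe), C6(H))
1. Last, the C2 hydroxyl is unmasked from a tert-butyl ether; the quinone ring, the only ring, is made before that in one thermal operation.
2. Key disconnection is C4(=O)–C5(OMe): 4π ring opening of a 4-hydroxy-4-[(Z)-2-methoxyvinyl]cyclobutenone gives a dienylketene whose ketene carbon closes onto the methoxy-bearing vinyl carbon (6π), followed by tautomerization and oxidation.
3. Enabling feature: C1(=O)–C2(OH)–C3(chain)–C4(=O) are four contiguous ring carbons, three of them oxygenated, which is the pattern of a squaric acid ring, and the para C1/C4 dioxygenation is what a ketene closure delivers; C5(OMe)=C6(H) is a two-carbon enol ether.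
4. The cyclobutenone comes from di-tert-butyl squarate by two carbanion additions: the C15 dienyl Grignard reagent (then TFAA), then (Z)-2-methoxyvinyllithium.
5. Side chain: copper-mediated coupling of non-8-yn-1-ol with 1-bromohex-2-yne, Lindlar semi-hydrogenation (sets both Z-alkenes), Appel bromination.

Key step: step 7

Assumption: (Z)-1-bromo-2-methoxyethene is treated as not purchasable and is made in step 5; the target is drawn as its 2-hydroxy-1,4-quinone tautomer.

**Step 1**
Reactants: 1 non-8-yn-1-ol; 2 1-bromohex-2-yne
Product: 3 pentadeca-8,11-diyn-1-ol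
Conditions: CuI, NaI, K2CO3, DMF, rt
Reagents that add atoms: none
Why: Copper-mediated sp–sp3 coupling, in which the copper acetylide of 1 displaces the propargylic bromide of 2 (iodide-assisted SN2), is the standard construction of skipped diynes and tolerates the free primary alcohol.

**Step 2**
Reactants: 3 pentadeca-8,11-diyn-1-ol
Product: 4 (8Z,11Z)-pentadeca-8,11-dien-1-ol
Conditions: H2 (1 atm), Pd/CaCO3 poisoned with Pb(OAc)2 (Lindlar catalyst), quinoline, EtOAc, 0 °C to rt, stopped after 2 equiv H2
Reagents that add atoms: none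
Why: Lindlar semi-hydrogenation delivers H2 syn to each alkyne on the poisoned palladium surface, which sets both Z-alkenes of the target, and quinoline with monitored H2 uptake limits over-reduction.

**Step 3**
Reactants: 4 (8Z,11Z)-pentadeca-8,11-dien-1-ol
Product: 5 (8Z,11Z)-1-bromopentadeca-8,11-diene
Conditions: CBr4, PPh3, CH2Cl2, 0 °C
Reagents that add atoms: tetrabromomethane BrC(Br)(Br)Br
Why: Appel reaction, in which bromide displaces the oxyphosphonium ion of the primary alcohol (SN2) under neutral conditions that leave the remote Z,Z-diene untouched.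

**Step 4**
Reactants: 5 (8Z,11Z)-1-bromopentadeca-8,11-diene; 6 di-tert-butyl squarate
Product: 10 3-tert-butoxy-4-[(8Z,11Z)-pentadeca-8,11-dien-1-yl]cyclobut-3-ene-1,2-dione, via Grignard reagent 7 (not isolated), via bromomagnesium alkoxide 8 (not isolated), via trifluoroacetate 9 (not isolated)
Conditions: Mg, THF, 40 °C; then 6, THF, −78 °C; then (CF3CO)2O, −78 °C to 0 °C; aq. NaHCO3
Reagents that add atoms: none
Why: The Grignard reagent adds 1,2 to one of the two equivalent carbonyls of the squarate, and O-trifluoroacetylation of the alkoxide triggers ionization with loss of one tert-butyl group to unveil the 1,2-dione, the standard addition/acylative rearrangement route from dialkyl squarates to 3-alkoxy-4-alkylcyclobutenediones.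

**Step 5**
Reactants: 11 methyl vinyl ether
Product: 13 (Z)-1-bromo-2-methoxyethene, via dibromo ether 12 (not isolated)
Conditions: Br2, pentane, −78 °C; then PhNEt2, 95 °C; distillation
Reagents that add atoms: bromine BrBr
Why: Bromination of the enol ether followed by amine-induced dehydrobromination of the α-bromo ether, the classical preparation of 2-bromovinyl ethers, should give mainly the Z isomer, the more stable one for 1-halo-2-alkoxyethenes.

**Step 6**
Reactants: 13 (Z)-1-bromo-2-methoxyethene; 10 3-tert-butoxy-4-[(8Z,11Z)-pentadeca-8,11-dien-1-yl]cyclobut-3-ene-1,2-dione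
Product: 16 3-tert-butoxy-4-hydroxy-4-[(Z)-2-methoxyethenyl]-2-[(8Z,11Z)-pentadeca-8,11-dien-1-yl]cyclobut-2-en-1-one (racemic), via vinyllithium 14 (not isolated), via lithium alkoxide 15 (not isolated)
Conditions: n-BuLi, Et2O, −78 °C; then 10, THF, −78 °C; H2O quench at −78 °C; filtration through basic Al2O3, used at once
Reagents that add atoms: none
Why: Bromine–lithium exchange gives the configurationally stable Z-vinyllithium (lithium cis to methoxy, so β-elimination is slow at −78 °C), which adds 1,2 to the ketone-like carbonyl of 10 next to the tert-butoxy-bearing carbon and not to the vinylogous ester carbonyl, the established regiochemistry for organolithium addition to 3-alkoxy-4-alkylcyclobutenediones; the new carbinol center is racemic and is destroyed in step 7.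

**Step 7**
Reactants: 16 3-tert-butoxy-4-hydroxy-4-[(Z)-2-methoxyethenyl]-2-[(8Z,11Z)-pentadeca-8,11-dien-1-yl]cyclobut-2-en-1-one
Product: 20 2-tert-butoxy-5-methoxy-3-[(8Z,11Z)-pentadeca-8,11-dien-1-yl]cyclohexa-2,5-diene-1,4-dione, via dienylketene 17 (not isolated), via cyclohexadienone 18 (not isolated), via hydroquinone 19 (not isolated)
Conditions: degassed toluene, 110 °C, argon; then Ag2O, rt
Reagents that add atoms: none
Why: Heating opens the cyclobutenone by conrotatory 4π electrocyclic cleavage of the bond between the carbonyl carbon and the carbinol carbon, and the donor hydroxyl rotates outward (torquoselectivity), so the methoxyvinyl group sits cis to the ketene in dienylketene 17. The ring is then closed by a thermal disrotatory 6π electrocyclization in which the ketene carbon bonds to the methoxy-bearing vinyl carbon (the C4–C5 bond of the quinone), giving cyclohexadienone 18 as the only ring formed. The sp3 C(H)(OMe) center of 18 is transient, since enolization aromatizes it to hydroquinone 19, which Ag2O oxidizes to the para-quinone; no stereocenter has to be controlled, and the Z,Z-diene is remote from the reacting π system and untouched under neutral, degassed conditions. The closest known reaction type is the Moore rearrangement of 4-alkenyl-4-hydroxycyclobutenones to hydroquinones and quinones. The step needs regiocontrol, fixed by the substitution pattern of 16 because only the bond to the carbinol carbon can open, and it needs tautomerization of 18 to outrun loss of methanol, which the neutral aprotic medium and the aromatic driving force should favour.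

**Step 8**
Reactants: 20 2-tert-butoxy-5-methoxy-3-[(8Z,11Z)-pentadeca-8,11-dien-1-yl]cyclohexa-2,5-diene-1,4-dione
Product: 21 2-hydroxy-5-methoxy-3-[(8Z,11Z)-pentadeca-8,11-dien-1-yl]cyclohexa-2,5-diene-1,4-dione (sorgoleone-360)
Conditions: CF3CO2H, CH2Cl2, 0 °C
Reagents that add atoms: none
Why: Acid-induced E1 cleavage of the tert-butyl vinylogous ester (tert-butyl cation lost as isobutene) is the established way from tert-butoxyquinones to hydroxyquinones, while the methyl vinylogous ester cannot ionize in this way and the non-conjugated Z,Z-diene should tolerate brief cold TFA.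

**Compound list**
1 | non-8-yn-1-ol | C#CCCCCCCCO | starting material
2 | 1-bromohex-2-yne | CCCC#CCBr | starting material
3 | pentadeca-8,11-diyn-1-ol | CCCC#CCC#CCCCCCCCO | intermediate
4 | (8Z,11Z)-pentadeca-8,11-dien-1-ol | CCC/C=C\C/C=C\CCCCCCCO | intermediate
5 | (8Z,11Z)-1-bromopentadeca-8,11-diene | CCC/C=C\C/C=C\CCCCCCCBr | intermediate
6 | di-tert-butyl squarate (3,4-di-tert-butoxycyclobut-3-ene-1,2-dione) | CC(C)(C)OC1=C(OC(C)(C)C)C(=O)C1=O | starting material
7 | [(8Z,11Z)-pentadeca-8,11-dien-1-yl]magnesium bromide | CCC/C=C\C/C=C\CCCCCCC[Mg]Br | intermediate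
8 | bromomagnesium 2,3-di-tert-butoxy-4-oxo-1-[(8Z,11Z)-pentadeca-8,11-dien-1-yl]cyclobut-2-en-1-olate (racemic) | CCC/C=C\C/C=C\CCCCCCCC1(O[Mg]Br)C(OC(C)(C)C)=C(OC(C)(C)C)C1=O | intermediate
9 | 2,3-di-tert-butoxy-4-oxo-1-[(8Z,11Z)-pentadeca-8,11-dien-1-yl]cyclobut-2-en-1-yl trifluoroacetate (racemic) | CCC/C=C\C/C=C\CCCCCCCC1(OC(=O)C(F)(F)F)C(OC(C)(C)C)=C(OC(C)(C)C)C1=O | intermediate
10 | 3-tert-butoxy-4-[(8Z,11Z)-pentadeca-8,11-dien-1-yl]cyclobut-3-ene-1,2-dione | CCC/C=C\C/C=C\CCCCCCCC1=C(OC(C)(C)C)C(=O)C1=O | intermediate
11 | methyl vinyl ether (methoxyethene) | COC=C | starting material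
12 | 1,2-dibromo-1-methoxyethane (racemic) | COC(Br)CBr | intermediate
13 | (Z)-1-bromo-2-methoxyethene | CO/C=C\Br | intermediate
14 | (Z)-2-methoxyvinyllithium | CO/C=C\[Li] | intermediate
15 | lithium alkoxide of 16 (racemic) | CCC/C=C\C/C=C\CCCCCCCC1=C(OC(C)(C)C)C(O[Li])(/C=C\OC)C1=O | intermediate
16 | 3-tert-butoxy-4-hydroxy-4-[(Z)-2-methoxyethenyl]-2-[(8Z,11Z)-pentadeca-8,11-dien-1-yl]cyclobut-2-en-1-one (racemic) | CCC/C=C\C/C=C\CCCCCCCC1=C(OC(C)(C)C)C(O)(/C=C\OC)C1=O | intermediate
17 | dienylketene: (3Z,5Z)-3-tert-butoxy-4-hydroxy-6-methoxy-2-[(8Z,11Z)-pentadeca-8,11-dien-1-yl]hexa-1,3,5-trien-1-one | CCC/C=C\C/C=C\CCCCCCCC(=C=O)/C(OC(C)(C)C)=C(O)\C=C/OC | intermediate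
18 | 3-tert-butoxy-4-hydroxy-6-methoxy-2-[(8Z,11Z)-pentadeca-8,11-dien-1-yl]cyclohexa-2,4-dien-1-one (racemic) | CCC/C=C\C/C=C\CCCCCCCC1=C(OC(C)(C)C)C(O)=CC(OC)C1=O | intermediate
19 | 2-tert-butoxy-5-methoxy-3-[(8Z,11Z)-pentadeca-8,11-dien-1-yl]benzene-1,4-diol | CCC/C=C\C/C=C\CCCCCCCc1c(OC(C)(C)C)c(O)cc(OC)c1O | intermediate
20 | 2-tert-butoxy-5-methoxy-3-[(8Z,11Z)-pentadeca-8,11-dien-1-yl]cyclohexa-2,5-diene-1,4-dione | CCC/C=C\C/C=C\CCCCCCCC1=C(OC(C)(C)C)C(=O)C=C(OC)C1=O | intermediate
21 | 2-hydroxy-5-methoxy-3-[(8Z,11Z)-pentadeca-8,11-dien-1-yl]cyclohexa-2,5-diene-1,4-dione (sorgoleone-360) | CCC/C=C\C/C=C\CCCCCCCC1=C(O)C(=O)C=C(OC)C1=O | target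

**Step count**
Total steps: 8. Longest linear sequence: 7 steps (1, 2, 3, 4, 6, 7, 8); step 5 is a one-step branch.

**Steps most likely to fail**

Step 6. The vinyllithium may decompose by β-elimination of lithium methoxide on warming, some attack may occur at the vinylogous ester carbonyl, and the tertiary allylic carbinol with its enol ether may ionize or hydrolyse during work-up. The fallback sets out from 10 (with 13 as the two-carbon source) and comes back at 20. Treating 13 with 2 equiv LiN(iPr)2 in THF at −78 °C should cause anti elimination of HBr and deprotonation to lithium methoxyacetylide F1. This robust sp carbanion should add to the same carbonyl of 10 and give, after aqueous quench, 3-tert-butoxy-4-hydroxy-4-(methoxyethynyl)-2-[(8Z,11Z)-pentadeca-8,11-dien-1-yl]cyclobut-2-en-1-one F2. Heating F2 in toluene at 80–110 °C should trigger the alkynyl variant of the Moore rearrangement: ring opening to the enynylketene, bonding of the ketene carbon to the methoxy-bearing alkyne carbon, and hydrogen transfer in the resulting ring diradical. This gives quinone 20 directly, without an oxidant and without the acid-labile enol ether carbinol.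

Step 7. Dienone 18 may expel methanol through its free enol instead of enolizing to the hydroquinone, the ketene may be captured by the carbinol oxygen if torquoselectivity erodes, and the bis-allylic position may autoxidize at 110 °C. The fallback sets out from 16 and comes back at 19. Silylation of 16 (Me3SiCl, Et3N, DMAP, CH2Cl2, 0 °C) should give 3-tert-butoxy-4-[(Z)-2-methoxyethenyl]-2-[(8Z,11Z)-pentadeca-8,11-dien-1-yl]-4-(trimethylsilyloxy)cyclobut-2-en-1-one F3, in which the oxygen can neither lactonize onto the ketene nor act as a free enol for methanol expulsion. Thermolysis in toluene should then give 3-tert-butoxy-6-methoxy-2-[(8Z,11Z)-pentadeca-8,11-dien-1-yl]-4-(trimethylsilyloxy)phenol F4. Desilylation with Bu4NF buffered by AcOH in THF at 0 °C should give hydroquinone 19, which is oxidized with Ag2O to 20 as in step 7.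

Step 2. Stopping a double semi-hydrogenation of a skipped diyne exactly at the diene stage may fail, with over-reduction or partial Z to E isomerization that is hard to correct by chromatography. The fallback sets out from 1 and comes back at 4. (Z)-1-Bromohex-2-ene F5, made from commercial (Z)-hex-2-en-1-ol with PBr3 in Et2O at −10 °C, is coupled with 1 under the CuI, NaI, K2CO3 conditions of step 1 (SN2 at the primary allylic carbon, Z geometry retained) to give (Z)-pentadec-11-en-8-yn-1-ol F6. One Z-alkene is thus bought ready-made, and only a single triple bond remains to be semi-hydrogenated over the catalyst of step 2, which is much easier to stop at one equivalent of H2.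

**Further compounds**
F1 | step 6 | lithium methoxyacetylide | COC#C[Li]
F2 | step 6 | 3-tert-butoxy-4-hydroxy-4-(methoxyethynyl)-2-[(8Z,11Z)-pentadeca-8,11-dien-1-yl]cyclobut-2-en-1-one (racemic) | CCC/C=C\C/C=C\CCCCCCCC1=C(OC(C)(C)C)C(O)(C#COC)C1=O
F3 | step 7 | 3-tert-butoxy-4-[(Z)-2-methoxyethenyl]-2-[(8Z,11Z)-pentadeca-8,11-dien-1-yl]-4-(trimethylsilyloxy)cyclobut-2-en-1-one (racemic) | CCC/C=C\C/C=C\CCCCCCCC1=C(OC(C)(C)C)C(O[Si](C)(C)C)(/C=C\OC)C1=O
F4 | step 7 | 3-tert-butoxy-6-methoxy-2-[(8Z,11Z)-pentadeca-8,11-dien-1-yl]-4-(trimethylsilyloxy)phenol | CCC/C=C\C/C=C\CCCCCCCc1c(OC(C)(C)C)c(O[Si](C)(C)C)cc(OC)c1O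
F5 | step 2 | (Z)-1-bromohex-2-ene | CCC/C=C\CBr
F6 | step 2 | (Z)-pentadec-11-en-8-yn-1-ol | CCC/C=C\CC#CCCCCCCCO
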